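If each capture is first order in its own nucleophile and both draw on one shared species, the ratio of other capture product to target at the start equals a constant times the ratio of the two charges, so I wanted that constant for the winter flask.

| setting | winter | dawn | flask |
|---|---|---|---|
| solid substrate | 5.0 × 10⁻⁴ M | 2.5 × 10⁻⁴ M | 5.0 × 10⁻⁴ M |
| first nucleophile | 0.95 equiv | 0.95 equiv | 0.950 equiv |
| second nucleophile | 1.3 equiv | 1.3 equiv | 1.30 equiv |
| protic impurity | 0.010 mM | 0.010 mM | 0.0100 mM |
| remark | the very flask that is asked about, followed so far | run made earlier |  |
| time |  |  | 2.0 min |

| run | time / s | other capture product / % | target / % |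
|---|---|---|---|
| winter | 10.0 | 25.5 | 15.6 |
| winter | 12.0 | 29.2 | 17.9 |
| winter | 15.0 | 33.9 | 19.0 |
| winter | 20.0 | 39.3 | 18.9 |
| dawn | 10.0 | 25.8 | 18.0 |
| dawn | 20.0 | 33.8 | 20.1 |
| dawn | 30.0 | 36.8 | 18.9 |
| dawn | 60.0 | 37.8 | 12.9 |
| dawn | 120 | 37.2 | 5.7 |

(scatter of a reading: 0.3 percentage points)

- share of other capture product in other capture product plus target at 0.80 s
- share of other capture product in other capture product plus target at 8.0 s
- share of other capture product in other capture product plus target at 2.0 min
- which of other capture product and target there is more of at 2.0 min

- given per volume of solution although it is solid: solid substrate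
- at the start none of the solid substrate is in solution

The substrate level cancels, since both charges are fractions of it, so dawn can serve winter. The charge ratio enters in full proportion, and it is given. The protic impurity, if it spent second nucleophile one for one, would take 1.54% of that charge. Target lost before a reading did matter: dawn's target fell from 12.9% to 5.7% between 60.0 s and 120 s, a late loss constant of 0.0136 s⁻¹, and target read at 10.0 s was roughly half that time old, so at that constant it had gone 0.0680 turnovers, which I added back, a correction too small if the loss runs with a reagent that had fallen by then.

That gave the selectivity factor, the other capture product made per target made at equal charges 0.979. With winter's charges the ratio was 1.34, so I reckoned a share of 57.2% at 0.80 s. In dawn, other capture product stood at 37.2% against 5.7% target at 120 s, so I expected it to lead in the winter flask too.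

The forecast, holding that “the flux share rises slowly with time”, gave 57%, 61% and 92%, with other capture product ahead.

The winter flask gave 56.3%, 60.3% and 93.8%, with 45.4% other capture product against 3.00% target.

    first nucleophile + intermediate → target (k = 17000 M⁻¹ s⁻¹)
    intermediate → solvolysis product (k = 3.90 s⁻¹)
    solid substrate ⇌ starting material, rate k3*(cs3 - [starting material]) while solid is left; crystals form when [starting material] > cs3 (solubility = 0.270 mM, k = 1.40 s⁻¹)
    second nucleophile + protic impurity → quenched reagent (k = 71000 M⁻¹ s⁻¹)
    first nucleophile + target → over-reaction product (k = 110 M⁻¹ s⁻¹)
    starting material → intermediate (k = 0.120 s⁻¹)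
    second nucleophile + intermediate → other capture product (k = 16000 M⁻¹ s⁻¹)

My share from the selectivity factor lay 0.90 percentage points above the winter flask's at 0.80 s. By 0.200 min the winter flask held 0% solid substrate and 35.0% starting material, which was still feeding the intermediate and both captures. By 1.00 min starting material was down to 0.110% and other capture product stood at 45.4%, while first nucleophile went on turning target into over-reaction product, 24.0% then and 30.2% at 2.00 min. With 5.20 equiv of second nucleophile, the factor gives a ratio of 5.36, a share of 84.3% at 0.80 s, and that neighbouring flask gave 83.9%.

The readings are calculated from invented constants.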